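**Plan**
Numbering: C1 is the CH2 on the furan, C6 bears OMe, C11 is the carbinol, C12 the quaternary carbon and C15 the lactone carbonyl. The enabling feature is the lactone ring (O, C12, C13, C14, C15). C12 carries a methyl group, the ring oxygen and the C13–C14–C15 acyl chain next to carbinol C11, so removing the ring oxygen leaves a 2-(1-hydroxyalkyl)-2-methylcyclobutanone (ring C12–C13–C14–C15). That ketone is the ring-expanded form of a cyclopropanol (C13, C14, C15) attached to a C11=C12 alkene.
Cuts, in retrosynthetic order: O–C12 of the lactone (Baeyer–Villiger), C12–C13 together with C11–O (epoxidation and 1,2-shift), C12–C15 (alkenyl metal plus cyclopropanone), C11=C12 (Wittig), C9–C10 (Johnson–Claisen), C7–C8 (Grignard), C5–C6 (Ireland–Claisen), C3–C4 (Grignard), C1=C2 (Horner–Wadsworth–Emmons).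
Forward, the chain grows linearly from 3-furaldehyde to the C1–C11 aldehyde. The three-membered ring is then attached, expanded to the four-membered ketone and oxidised to the five-membered lactone.
Stereochemistry: a CBS reduction sets a C3 carbinol, and the Ireland–Claisen chair relays its configuration to C6 (S). Both E alkenes come from chair Claisen transition states, and the Z C11=C12 alkene comes from an iodo-ylide Wittig reaction. A chiral bishydroxamate catalyst selects the alkene face (C11, R), the anti 1,2-shift fixes C12 (S) relative to it, and the Baeyer–Villiger migration retains C12.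

Key step: step 14

Assumption: the sense of induction of the hafnium–bishydroxamate catalyst on a cyclopropanol is not established, so the route is written with the (R,R)-ligand as the one that oxidises the 11Re,12Re face; if a trial on a simple (Z)-1-alkenylcyclopropanol shows the opposite sense, the equally available (S,S)-ligand takes its place.

Step 1
Reactants: 1 3-furaldehyde; 2 diethyl (N-methoxy-N-methylcarbamoylmethyl)phosphonate
Product: 3 (E)-3-(furan-3-yl)-N-methoxy-N-methylprop-2-enamide
Conditions: NaH, THF, 0 °C to rt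
Reagents that add atoms: none
Why: Horner–Wadsworth–Emmons olefination of an aromatic aldehyde with a stabilised phosphonoacetamide anion is reliably E-selective, forms C1=C2 and installs the Weinreb amide needed in step 3.

Step 2
Reactants: 3 (E)-3-(furan-3-yl)-N-methoxy-N-methylprop-2-enamide
Product: 4 3-(furan-3-yl)-N-methoxy-N-methylpropanamide
Conditions: H2 (1 atm), Pd/C, EtOAc, rt, stopped after 1 equiv H2
Reagents that add atoms: none
Why: Catalytic hydrogenation should saturate the unhindered conjugated alkene well before the aromatic furan or the N–O bond reacts, provided uptake is limited to one equivalent.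

Step 3
Reactants: 4 3-(furan-3-yl)-N-methoxy-N-methylpropanamide; 5 isopropenylmagnesium bromide
Product: 6 1-(furan-3-yl)-4-methylpent-4-en-3-one
Conditions: THF, 0 °C; poured into cold 1 M HCl
Reagents that add atoms: none
Why: In this Weinreb ketone synthesis the chelated tetrahedral magnesium adduct survives until the quench, so only one addition occurs (C3–C4 bond), and the cold acid keeps the released amine protonated and away from the enone.

Step 4
Reactants: 6 1-(furan-3-yl)-4-methylpent-4-en-3-one
Product: 7 (3S)-1-(furan-3-yl)-4-methylpent-4-en-3-ol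
Conditions: (R)-Me-CBS oxazaborolidine (15 mol %), catecholborane, toluene, −78 °C; aqueous work-up
Reagents that add atoms: none
Why: In the Corey–Bakshi–Shibata reduction the ketone binds the (R)-oxazaborolidine–borane complex with the branched isopropenyl group as the large substituent, so hydride should give the (S)-carbinol, and catecholborane at low temperature does not hydroborate the 1,1-disubstituted alkene.

Step 5
Reactants: 7 (3S)-1-(furan-3-yl)-4-methylpent-4-en-3-ol; 8 methoxyacetic acid
Product: 9 (3S)-1-(furan-3-yl)-4-methylpent-4-en-3-yl 2-methoxyacetate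
Conditions: DCC, DMAP (cat.), CH2Cl2, 0 °C to rt
Reagents that add atoms: none
Why: Steglich esterification acylates the secondary allylic alcohol at oxygen under neutral conditions, so the carbinol stereocentre is not touched.

Step 6
Reactants: 9 (3S)-1-(furan-3-yl)-4-methylpent-4-en-3-yl 2-methoxyacetate
Product: 12 (2S,4E)-7-(furan-3-yl)-2-methoxy-4-methylhept-4-enoic acid, via (Z)-silyl ketene acetal 10 (not isolated), via trimethylsilyl ester 11 (not isolated)
Conditions: LiN(iPr)2, THF, −78 °C; TMSCl, −78 °C to rt; aq. citric acid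
Reagents that add atoms: chlorotrimethylsilane, C[Si](C)(C)Cl (its silyl group is carried only by 10 and 11)
Why: In the glycolate Ireland–Claisen rearrangement, lithium chelation between the enolate and methoxy oxygens fixes the (Z)-ketene acetal, and the chair with the furylethyl chain equatorial forms C5–C6, makes C3=C4 E and relays the (S)-carbinol configuration to (S)-C6.

Step 7
Reactants: 12 (2S,4E)-7-(furan-3-yl)-2-methoxy-4-methylhept-4-enoic acid
Product: 13 methyl (2S,4E)-7-(furan-3-yl)-2-methoxy-4-methylhept-4-enoate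
Conditions: MeI, K2CO3, DMF, rt
Reagents that add atoms: iodomethane, C[I]
Why: SN2 O-alkylation of the carboxylate needs only a weak base, which leaves the α-methoxy stereocentre unaffected.

Step 8
Reactants: 13 methyl (2S,4E)-7-(furan-3-yl)-2-methoxy-4-methylhept-4-enoate; 5 isopropenylmagnesium bromide
Product: 15 (4S,6E)-9-(furan-3-yl)-4-methoxy-2,6-dimethylnona-1,6-dien-3-ol (both C3 epimers), via α-methoxy aldehyde 14 (not isolated)
Conditions: iBu2AlH, CH2Cl2, −78 °C; then 5 in THF, −78 to 0 °C; aq. potassium sodium tartrate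
Reagents that add atoms: none
Why: One-pot partial reduction and Grignard addition works because the chelated aluminium hemiacetal of an α-alkoxy ester releases aldehyde only as the Grignard reagent traps it (C7–C8 bond), so the epimerisable aldehyde is never handled, and the new carbinol centre is erased in step 9.

Step 9
Reactants: 15 (4S,6E)-9-(furan-3-yl)-4-methoxy-2,6-dimethylnona-1,6-dien-3-ol; 16 triethyl orthoacetate
Product: 18 ethyl (4E,6S,8E)-11-(furan-3-yl)-6-methoxy-4,8-dimethylundeca-4,8-dienoate, via mixed ketene acetal 17 (not isolated)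
Conditions: 16 (excess), EtCO2H (cat.), 140 °C, EtOH distilled off
Reagents that add atoms: none
Why: In the Johnson–Claisen rearrangement both carbinol epimers react through chairs that keep the branched C6 substituent equatorial and away from the ethoxy group, so C9–C10 forms, C7=C8 should come out E and C6 is not involved.

Step 10
Reactants: 18 ethyl (4E,6S,8E)-11-(furan-3-yl)-6-methoxy-4,8-dimethylundeca-4,8-dienoate
Product: 19 (4E,6S,8E)-11-(furan-3-yl)-6-methoxy-4,8-dimethylundeca-4,8-dienal
Conditions: iBu2AlH (1.05 equiv), toluene, −78 °C; aq. potassium sodium tartrate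
Reagents that add atoms: none
Why: Partial ester reduction stops at the aluminium hemiacetal at −78 °C, and the aldehyde appears only on work-up.

Step 11
Reactants: 19 (4E,6S,8E)-11-(furan-3-yl)-6-methoxy-4,8-dimethylundeca-4,8-dienal; 20 ethyltriphenylphosphonium bromide
Product: 24 3-[(3E,6S,7E,11Z)-12-iodo-6-methoxy-4,8-dimethyltrideca-3,7,11-trien-1-yl]furan, via ethylidene ylide 21 (not isolated), via iodoethylphosphonium iodide 22 (not isolated), via iodoethylidene ylide 23 (not isolated)
Conditions: 20, n-BuLi, THF, rt; I2, −78 °C; NaN(SiMe3)2, −20 °C; then 19, −78 to −20 °C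
Reagents that add atoms: iodine, [I][I]
Why: In this Stork–Zhao-type Wittig olefination the non-stabilised α-iodo ylide reacts under kinetic control through the cis-oxaphosphetane, which places C10 and iodine on the same side of the new C11=C12 bond (Z).

Step 12
Reactants: 25 (1-ethoxycyclopropoxy)trimethylsilane
Product: 26 1-(phenylsulfonyl)cyclopropan-1-ol
Conditions: PhSO2Na, HCO2H, H2O, rt
Reagents that add atoms: sodium benzenesulfinate, [Na+].[O-]S(=O)c1ccccc1
Why: Acid unmasks the cyclopropanone hemiketal and sulfinic acid adds to the strained carbonyl carbon, as in α-hydroxy sulfone formation from aldehydes, to give a storable cyclopropanone equivalent that loses sulfinate far more readily than the hemiketal loses ethoxide.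

Step 13
Reactants: 24 3-[(3E,6S,7E,11Z)-12-iodo-6-methoxy-4,8-dimethyltrideca-3,7,11-trien-1-yl]furan; 26 1-(phenylsulfonyl)cyclopropan-1-ol
Product: 29 1-[(2Z,6E,8S,10E)-13-(furan-3-yl)-8-methoxy-6,10-dimethyltrideca-2,6,10-trien-2-yl]cyclopropan-1-ol, via alkenyllithium 27 (not isolated), via cyclopropanone 28 (not isolated)
Conditions: 24, t-BuLi (2 equiv), Et2O, −78 °C; added to 26 (2 equiv) + MeMgBr (2 equiv), THF, −78 °C; to 0 °C; pH 7 buffer; Et3N-washed silica
Reagents that add atoms: tert-butyllithium, [Li]C(C)(C)C (its lithium is carried only by 27)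
Why: Iodine–lithium exchange keeps the alkene geometry and outruns furan metalation at −78 °C, and 1,2-addition of the alkenyl metal to cyclopropanone, released from the magnesium alkoxide of 26 by loss of sulfinate, forms C12–C15 with relief of angle strain at the sp2 ring carbon.

Step 14
Reactants: 29 1-[(2Z,6E,8S,10E)-13-(furan-3-yl)-8-methoxy-6,10-dimethyltrideca-2,6,10-trien-2-yl]cyclopropan-1-ol
Product: 31 (2S)-2-[(1R,4E,6S,8E)-11-(furan-3-yl)-1-hydroxy-6-methoxy-4,8-dimethylundeca-4,8-dien-1-yl]-2-methylcyclobutan-1-one, via epoxy cyclopropanol 30 (not isolated)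
Conditions: Hf(OtBu)4 (10 mol %), (1R,2R)-N,N'-dihydroxy-N,N'-bis(diphenylacetyl)cyclohexane-1,2-diamine (12 mol %), cumene hydroperoxide (1.5 equiv), MgO, toluene, 0 °C to rt
Reagents that add atoms: cumene hydroperoxide, CC(C)(OO)c1ccccc1
Why: Proposed new method: the cyclopropanol oxygen of 29 and the hydroperoxide bind to the hafnium–bishydroxamate complex, peroxide oxygen passes to the neighbouring C11=C12 bond and closes the oxirane (O, C11, C12) of 30 by [2+1] oxygen transfer, and as the Lewis acid loosens the tertiary C12–O bond the cyclopropane C15–C13 bond lying anti to it shifts to C12 while the carbinol oxygen becomes the C15 ketone. The closest known reactions are the achiral hydroxyl-directed (VO(acac)2/TBHP or peracid) epoxidation–semipinacol expansion of 1-alkenylcyclopropanols and the Hf(OtBu)4–bishydroxamic acid epoxidation of acyclic tertiary allylic alcohols, and what is new is ligand-controlled face selection on a cyclopropanol. The cyclobutanone ring (C12, C13, C14, C15) therefore closes by a three-to-four ring expansion (1,2-shift) and not by joining chain ends, driven by oxirane opening and C=O formation and helped by the high migratory aptitude of the bent cyclopropane bond. C11 (R) is set by the ligand, which decides that the 11Re,12Re face receives oxygen, and C12 (S) is set relative to C11 by the stereospecific anti shift (inversion at C12) acting on the Z alkene. The step must oxidise one of three trisubstituted alkenes and spare the furan, which is secured because only C11=C12 is allylic to the sole hydroxyl group that can bind the metal and an alkyl hydroperoxide is inert to alkenes it is not delivered to. Tetravalent hafnium is preferred to pentavalent vanadium because it is redox-inert and cannot open the cyclopropanol by one-electron oxidation, and MgO keeps the medium free of acid that would protonate the alkenylcyclopropanol.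

Step 15
Reactants: 31 (2S)-2-[(1R,4E,6S,8E)-11-(furan-3-yl)-1-hydroxy-6-methoxy-4,8-dimethylundeca-4,8-dien-1-yl]-2-methylcyclobutan-1-one
Product: 32 (5S)-5-[(1R,4E,6S,8E)-11-(furan-3-yl)-1-hydroxy-6-methoxy-4,8-dimethylundeca-4,8-dien-1-yl]-5-methyloxolan-2-one (CNP0306177.2)
Conditions: 30 % aq. H2O2 (excess), LiOH (1 equiv), THF/H2O, 0 °C; aq. Na2SO3; NaH2PO4 to pH 5
Reagents that add atoms: hydrogen peroxide, OO
Why: In the Baeyer–Villiger oxidation hydroperoxide anion adds to the strained cyclobutanone, the more substituted C12 migrates to oxygen with retention, nucleophilic peroxide ignores the electron-rich furan and alkenes, and excess H2O2 holds the basicity at the hydroperoxide level that β-hydroxy carbonyl compounds normally tolerate without retro-aldol cleavage.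

**Compound list**
1 | 3-furaldehyde | O=Cc1ccoc1 | starting material
2 | diethyl (N-methoxy-N-methylcarbamoylmethyl)phosphonate | CCOP(=O)(CC(=O)N(C)OC)OCC | starting material
3 | (E)-3-(furan-3-yl)-N-methoxy-N-methylprop-2-enamide | CON(C)C(=O)/C=C/c1ccoc1 | intermediate
4 | 3-(furan-3-yl)-N-methoxy-N-methylpropanamide | CON(C)C(=O)CCc1ccoc1 | intermediate
5 | isopropenylmagnesium bromide | CC(=C)[Mg]Br | starting material
6 | 1-(furan-3-yl)-4-methylpent-4-en-3-one | CC(=C)C(=O)CCc1ccoc1 | intermediate
7 | (3S)-1-(furan-3-yl)-4-methylpent-4-en-3-ol | CC(=C)[C@@H](O)CCc1ccoc1 | intermediate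
8 | methoxyacetic acid | COCC(=O)O | starting material
9 | (3S)-1-(furan-3-yl)-4-methylpent-4-en-3-yl 2-methoxyacetate | CC(=C)[C@@H](OC(=O)COC)CCc1ccoc1 | intermediate
10 | (Z)-trimethylsilyl ketene acetal of 9 (OMe cis to OSiMe3) | CO/C=C(\O[Si](C)(C)C)O[C@@H](CCc1ccoc1)C(C)=C | intermediate
11 | trimethylsilyl (2S,4E)-7-(furan-3-yl)-2-methoxy-4-methylhept-4-enoate | CO[C@@H](C/C(C)=C/CCc1ccoc1)C(=O)O[Si](C)(C)C | intermediate
12 | (2S,4E)-7-(furan-3-yl)-2-methoxy-4-methylhept-4-enoic acid | CO[C@@H](C/C(C)=C/CCc1ccoc1)C(=O)O | intermediate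
13 | methyl (2S,4E)-7-(furan-3-yl)-2-methoxy-4-methylhept-4-enoate | CO[C@@H](C/C(C)=C/CCc1ccoc1)C(=O)OC | intermediate
14 | (2S,4E)-7-(furan-3-yl)-2-methoxy-4-methylhept-4-enal | CO[C@@H](C/C(C)=C/CCc1ccoc1)C=O | intermediate
15 | (4S,6E)-9-(furan-3-yl)-4-methoxy-2,6-dimethylnona-1,6-dien-3-ol, both C3 epimers | CO[C@@H](C/C(C)=C/CCc1ccoc1)C(O)C(C)=C | intermediate
16 | triethyl orthoacetate | CCOC(C)(OCC)OCC | starting material
17 | 1-ethoxyvinyl ether of 15 (mixed ketene acetal) | C=C(OCC)OC(C(C)=C)[C@@H](OC)C/C(C)=C/CCc1ccoc1 | intermediate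
18 | ethyl (4E,6S,8E)-11-(furan-3-yl)-6-methoxy-4,8-dimethylundeca-4,8-dienoate | CO[C@H](/C=C(\C)CCC(=O)OCC)C/C(C)=C/CCc1ccoc1 | intermediate
19 | (4E,6S,8E)-11-(furan-3-yl)-6-methoxy-4,8-dimethylundeca-4,8-dienal | CO[C@H](/C=C(\C)CCC=O)C/C(C)=C/CCc1ccoc1 | intermediate
20 | ethyltriphenylphosphonium bromide | CC[P+](c1ccccc1)(c1ccccc1)c1ccccc1.[Br-] | starting material
21 | ethylidenetriphenylphosphorane | CC=P(c1ccccc1)(c1ccccc1)c1ccccc1 | intermediate
22 | (1-iodoethyl)triphenylphosphonium iodide | CC(I)[P+](c1ccccc1)(c1ccccc1)c1ccccc1.[I-] | intermediate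
23 | (1-iodoethylidene)triphenylphosphorane | CC(I)=P(c1ccccc1)(c1ccccc1)c1ccccc1 | intermediate
24 | 3-[(3E,6S,7E,11Z)-12-iodo-6-methoxy-4,8-dimethyltrideca-3,7,11-trien-1-yl]furan | CO[C@H](/C=C(\C)CC/C=C(/C)I)C/C(C)=C/CCc1ccoc1 | intermediate
25 | (1-ethoxycyclopropoxy)trimethylsilane | CCOC1(O[Si](C)(C)C)CC1 | starting material
26 | 1-(phenylsulfonyl)cyclopropan-1-ol | OC1(CC1)S(=O)(=O)c1ccccc1 | intermediate
27 | (Z)-alkenyllithium from 24 (Li in place of iodine, geometry kept) | CO[C@H](/C=C(\C)CC/C=C(/C)[Li])C/C(C)=C/CCc1ccoc1 | intermediate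
28 | cyclopropanone | O=C1CC1 | intermediate
29 | 1-[(2Z,6E,8S,10E)-13-(furan-3-yl)-8-methoxy-6,10-dimethyltrideca-2,6,10-trien-2-yl]cyclopropan-1-ol | CO[C@H](/C=C(\C)CC/C=C(/C)C1(O)CC1)C/C(C)=C/CCc1ccoc1 | intermediate
30 | 1-{(2R,3R)-3-[(3E,5S,7E)-10-(furan-3-yl)-5-methoxy-3,7-dimethyldeca-3,7-dien-1-yl]-2-methyloxiran-2-yl}cyclopropan-1-ol | CO[C@H](/C=C(\C)CC[C@H]1O[C@@]1(C)C1(O)CC1)C/C(C)=C/CCc1ccoc1 | intermediate
31 | (2S)-2-[(1R,4E,6S,8E)-11-(furan-3-yl)-1-hydroxy-6-methoxy-4,8-dimethylundeca-4,8-dien-1-yl]-2-methylcyclobutan-1-one | CO[C@H](/C=C(\C)CC[C@@H](O)[C@]1(C)CCC1=O)C/C(C)=C/CCc1ccoc1 | intermediate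
32 | (5S)-5-[(1R,4E,6S,8E)-11-(furan-3-yl)-1-hydroxy-6-methoxy-4,8-dimethylundeca-4,8-dien-1-yl]-5-methyloxolan-2-one | CO[C@H](/C=C(\C)CC[C@@H](O)[C@]1(C)CCC(=O)O1)C/C(C)=C/CCc1ccoc1 | target

**Step count**
Total steps: 15. Longest linear sequence: 14 (steps 1–11 and 13–15). Step 12 is a one-step side branch.

**Steps most likely to fail**

Step 14. The catalyst may discriminate poorly between the two alkene faces of a cyclopropanol. Stereospecificity may also erode if the C12–O bond ionises fully before the shift, and the cyclopropanol may ring-open before oxygen transfer.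
- The fallback uses known chemistry, sets out from aldehyde 19 and returns at target 32.
- A stabilised Wittig reaction with Ph3P=C(CH3)CO2Et should give the (E)-2-methyl enoate F1, and iBu2AlH should give the (E)-allylic alcohol F2.
- Sharpless asymmetric epoxidation (Ti(OiPr)4, D-(−)-diethyl tartrate, TBHP, 4 Å molecular sieves, CH2Cl2, −20 °C) touches only the alkene next to the titanium-bound hydroxyl and should give the (11R,12R)-epoxy alcohol F3.
- Parikh–Doering oxidation leads to the epoxy aldehyde F4, and Wittig reaction with Ph3P=CHCO2Me leads to the epoxy enoate F5.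
- Diimide (2-nitrobenzenesulfonohydrazide, Et3N) saturates only the disubstituted conjugated alkene to give the epoxy ester F6.
- Saponification with LiOH gives the epoxy acid F7. On mild acidification this closes the lactone by 5-exo attack of the carboxyl oxygen at tertiary C12 with inversion.
- Anti addition of two oxygens across the E alkene gives the same 11R,12S pair, which is 32.

Step 13. The hindered Z-alkenyl metal may capture the short-lived cyclopropanone too slowly, so that protonation of the organometallic and oligomerisation of the ketone take over.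
- The fallback sets out from aldehyde 19 and returns at cyclopropanol 29, bypassing steps 11 and 12 as well.
- Still–Gennari olefination with methyl 2-[bis(2,2,2-trifluoroethoxy)phosphoryl]propanoate (KN(SiMe3)2, 18-crown-6, THF, −78 °C) should give the (Z)-2-methyl enoate F8.
- Kulinkovich cyclopropanation (EtMgBr, Ti(OiPr)4, THF, 0 °C to rt) turns the ester carbonyl of F8 into the cyclopropanol carbon C15, with C13 and C14 supplied by the Grignard reagent.

Step 15. The free β-hydroxy ketone may undergo retro-aldol cleavage, which would scramble C11 and C12, and the acyl group may migrate to the C11 hydroxyl under basic peroxide.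
- The fallback sets out from cyclobutanone 31 and returns at target 32.
- Silylation (TESOTf, 2,6-lutidine, CH2Cl2, −78 °C) gives the triethylsilyl ether F9, which has no alkoxide to start the fragmentation.
- Baeyer–Villiger oxidation with H2O2/NaOH in THF/MeOH at 0 °C gives the silylated lactone F10, and HF·pyridine in THF at 0 °C frees the carbinol.

**Further compounds**
F1 | step 14 | ethyl (2E,6E,8S,10E)-13-(furan-3-yl)-8-methoxy-2,6,10-trimethyltrideca-2,6,10-trienoate | CO[C@H](/C=C(\C)CC/C=C(\C)C(=O)OCC)C/C(C)=C/CCc1ccoc1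
F2 | step 14 | (2E,6E,8S,10E)-13-(furan-3-yl)-8-methoxy-2,6,10-trimethyltrideca-2,6,10-trien-1-ol | CO[C@H](/C=C(\C)CC/C=C(\C)CO)C/C(C)=C/CCc1ccoc1
F3 | step 14 | {(2R,3R)-3-[(3E,5S,7E)-10-(furan-3-yl)-5-methoxy-3,7-dimethyldeca-3,7-dien-1-yl]-2-methyloxiran-2-yl}methanol | CO[C@H](/C=C(\C)CC[C@H]1O[C@]1(C)CO)C/C(C)=C/CCc1ccoc1
F4 | step 14 | (2S,3R)-3-[(3E,5S,7E)-10-(furan-3-yl)-5-methoxy-3,7-dimethyldeca-3,7-dien-1-yl]-2-methyloxirane-2-carbaldehyde | CO[C@H](/C=C(\C)CC[C@H]1O[C@]1(C)C=O)C/C(C)=C/CCc1ccoc1
F5 | step 14 | methyl (2E)-3-{(2R,3R)-3-[(3E,5S,7E)-10-(furan-3-yl)-5-methoxy-3,7-dimethyldeca-3,7-dien-1-yl]-2-methyloxiran-2-yl}prop-2-enoate | CO[C@H](/C=C(\C)CC[C@H]1O[C@]1(C)/C=C/C(=O)OC)C/C(C)=C/CCc1ccoc1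
F6 | step 14 | methyl 3-{(2R,3R)-3-[(3E,5S,7E)-10-(furan-3-yl)-5-methoxy-3,7-dimethyldeca-3,7-dien-1-yl]-2-methyloxiran-2-yl}propanoate | CO[C@H](/C=C(\C)CC[C@H]1O[C@]1(C)CCC(=O)OC)C/C(C)=C/CCc1ccoc1
F7 | step 14 | 3-{(2R,3R)-3-[(3E,5S,7E)-10-(furan-3-yl)-5-methoxy-3,7-dimethyldeca-3,7-dien-1-yl]-2-methyloxiran-2-yl}propanoic acid | CO[C@H](/C=C(\C)CC[C@H]1O[C@]1(C)CCC(=O)O)C/C(C)=C/CCc1ccoc1
F8 | step 13 | methyl (2Z,6E,8S,10E)-13-(furan-3-yl)-8-methoxy-2,6,10-trimethyltrideca-2,6,10-trienoate | CO[C@H](/C=C(\C)CC/C=C(/C)C(=O)OC)C/C(C)=C/CCc1ccoc1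
F9 | step 15 | triethylsilyl ether of 31 at the C11 oxygen | CO[C@H](/C=C(\C)CC[C@@H](O[Si](CC)(CC)CC)[C@]1(C)CCC1=O)C/C(C)=C/CCc1ccoc1
F10 | step 15 | triethylsilyl ether of 32 at the C11 oxygen | CO[C@H](/C=C(\C)CC[C@@H](O[Si](CC)(CC)CC)[C@]1(C)CCC(=O)O1)C/C(C)=C/CCc1ccoc1
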